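A direct plan would make ring C by an auxiliary-controlled Birch alkylation that sets C8, tie it through a C6–O–C7 ester to a seven-membered chloro enone acid (ester A1), and then, in one flask, join C9 to C10 by Lewis acid Michael addition, contract the seven-membered ring to ring A by Favorskii rearrangement and unmask the enone (lactone acid A2). Vinyl radical closure of ring D, saponification to hydroxy diacid A3 and oxidation would finish. Its weakest points would be:
(a) the three-phase Michael/Favorskii/hydrolysis operation, because C9, C10, C4 and C5 would rest on conformational arguments alone, for a mixture of C4 epimers, against HCl loss and acyl cleavage, on the most valuable convergent material;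
(b) the run-up, because about eight steps (amide coupling, silyl blocking, Birch alkylation, auxiliary cleavage, chlorination, ring expansion, selenoxide elimination, ester cleavage) would buy one stereocentre and a racemic acceptor;
(c) the late hydroxide opening of the ε-lactone, because the C9–C10 bond lies α to the C11 ketone and β to the C6 carbonyl, so retro-Michael cleavage or C9 epimerisation could undo the key step at the very end.

**Plan of the new route.** The retrosynthesis cuts C11–C12 and C13–C16 together, then C8–C14 and C8–C15 (enolate alkylations), C9–C10 (radical conjugate addition) and C5–C10, C10–C1, C3–C4 (ring A built around nitroethane). Ring A arises first; rings C and D arise together in the last C–C bond-forming step. One chiral butenolide is used twice and supplies C19–C4–C5–C6 as well as C7–C8–C9–C11, so every stereocentre is relayed from its acetal carbon. The key step is possible because quaternary C8 carries two three-carbon arms (C14–C13–C12 and C15–C16–C17) next to C9, whose C11 carbonyl lies 1,6 to C12 while C13 lies 1,5 to C16. A C11 acyl radical can therefore zip this 1,6-enyne into the bicyclo[3.2.1]octane and leave the C11 ketone and the C16=C17 methylene in place. No Favorskii step, no hydroxide opening of a tether and no steps spent only on an auxiliary occur; the aldehyde and the acids are released last under neutral conditions.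

Key step: step 13

Remarks: atom numbers are those of ent-kaurane (C18 methyl and C19 carboxyl on C4, C20 methyl on C10). Assumption: (5S)-5-(d-menthyloxy)furan-2(5H)-one (1) is taken as a commercial reagent; otherwise it is one condensation from (+)-menthol and 5-hydroxyfuran-2(5H)-one.

Step 1
Reactants: 1 (5S)-5-(d-menthyloxy)furan-2(5H)-one; 2 nitroethane
Product: 3 (4R,5S)-5-(d-menthyloxy)-4-(1-nitroethyl)dihydrofuran-2(3H)-one
Conditions: 2 (5 equiv), DBU (0.2 equiv), MeCN, 0 to 23 °C
Reagents that add atoms: none
Why: Base-catalysed Michael addition of the nitronate to this butenolide should take place anti to the menthyloxy group, which sets C5, while the nitro-bearing C10 forms as an epimer mixture that is of no consequence because it later becomes a radical centre.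

Step 2
Reactants: 3 (4R,5S)-5-(d-menthyloxy)-4-(1-nitroethyl)dihydrofuran-2(3H)-one; 4 1-chloro-3-iodopropane
Product: 5 C4-(3-chloropropyl) nitro lactone acetal
Conditions: LiN(iPr)2 (2.2 equiv), THF, −78 °C; 4, DMPU, −78 to −20 °C
Reagents that add atoms: none
Why: In the dianion (nitronate plus lactone enolate) only the far more nucleophilic enolate carbon C4 should be C-alkylated, and only by the iodide end of 4, which attaches C3–C2–C1; the C4 configuration formed here is reset in step 4.

Step 3
Reactants: 5 C4-(3-chloropropyl) nitro lactone acetal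
Product: 6 ring A nitro lactone acetal (bicyclic)
Conditions: DBU, NaI (cat.), DMSO, 40 °C
Reagents that add atoms: none
Why: Intramolecular C-alkylation of the secondary nitronate (6-exo-tet, iodide-assisted) should close ring A through the C10–C1 bond and make C10 quaternary, since O-alkylation would need an eight-membered ring.

Step 4
Reactants: 6 ring A nitro lactone acetal (bicyclic); 7 iodomethane
Product: 8 C4-methylated ring A nitro lactone acetal
Conditions: LiN(iPr)2, THF, −78 °C; 7, −78 to −20 °C
Reagents that add atoms: none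
Why: Alkylation of the ring-fusion lactone enolate should occur on the face of C4 remote from the C5–C10 bond and give the cis-fused bicycle (C18 trans and C3 cis to C10), so that C19 and C6 end up cis on ring A as in the target.

Step 5
Reactants: 8 C4-methylated ring A nitro lactone acetal
Product: 9 cis-fused ring A nitro anhydride
Conditions: CrO3, aq H2SO4, acetone, 0 to 23 °C
Reagents that add atoms: water, O
Why: Jones oxidation hydrolyses the menthyl acetal in the acidic medium and oxidises the C6 lactol to the carbonyl level, giving the stable cis-fused anhydride without any base, which the new β-nitro carbonyl unit would not tolerate.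

Step 6
Reactants: 9 cis-fused ring A nitro anhydride; 1 (5S)-5-(d-menthyloxy)furan-2(5H)-one
Product: 10 ring A anhydride joined at C10 to the C9 lactone acetal
Conditions: 1 (3 equiv), Bu3SnH (1.5 equiv, syringe pump), AIBN (0.2 equiv), benzene, 80 °C
Reagents that add atoms: none
Why: Tin-mediated denitration gives the nucleophilic tertiary C10 radical from either C10 epimer (Giese reaction), which should add to the β-carbon C9 of the butenolide anti to its menthyloxy group (sets C9) and from the convex face of the cis-fused anhydride, anti to the C5–C6 bond (sets C10 with C20 cis to C6 and C19).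

Step 7
Reactants: 10 ring A anhydride joined at C10 to the C9 lactone acetal; 11 allyl alcohol; 12 allyl bromide
Product: 14 diallyl ester lactone acetal, via mono-allyl ester acid 13 (not isolated)
Conditions: 11 (5 equiv), DMAP (cat.), CH2Cl2, 23 °C; then 12, Cs2CO3, DMF, 23 °C
Reagents that add atoms: none
Why: Alcoholysis of the ring A anhydride followed by O-alkylation of the remaining caesium carboxylate turns both carboxyl groups into allyl esters, whichever carbonyl is opened first, and these esters withstand the later enolate, oxidation and radical steps and leave under neutral conditions.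

Step 8
Reactants: 14 diallyl ester lactone acetal; 15 (3-bromoprop-1-yn-1-yl)trimethylsilane
Product: 16 C8-(3-trimethylsilylpropargyl) lactone acetal
Conditions: LiN(iPr)2, THF, −78 °C; 15, DMPU, −78 to −40 °C
Reagents that add atoms: none
Why: Kinetic deprotonation should occur only at C8 of the γ-lactone (C4 is quaternary and C5–H is shielded by two quaternary neighbours), and alkylation installs the C15–C16–C17 arm; the C8 configuration is reset in the next step.

Step 9
Reactants: 16 C8-(3-trimethylsilylpropargyl) lactone acetal; 12 allyl bromide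
Product: 18 C8-allyl C8-propargyl lactone acetal, via silylalkyne 17 (not isolated)
Conditions: LiN(iPr)2, THF–DMPU, −78 °C; 12, −78 to −20 °C; then Bu4NF, AcOH, THF, 0 °C
Reagents that add atoms: none
Why: The second alkylation of the C8 enolate should occur anti to the bulky ring A substituent on C9, as is the rule for β-substituted γ-lactone enolates, so the allyl arm (C14–C13–C12) is trans and the propargyl arm cis to C10, which fixes quaternary C8; buffered fluoride then frees the terminal alkyne.

Step 10
Reactants: 18 C8-allyl C8-propargyl lactone acetal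
Product: 19 C7/C11 succinic anhydride
Conditions: CrO3, aq H2SO4, acetone, 0 to 23 °C
Reagents that add atoms: water, O
Why: Jones oxidation as in step 5 converts the second lactone acetal into the 2,2,3-trisubstituted succinic anhydride, which brings C11 to the acid level while the allyl esters, the alkene and the alkyne survive.

Step 11
Reactants: 19 C7/C11 succinic anhydride
Product: 21 C7 triethylsilyl ether C11 acid, via sodium hydroxy carboxylate 20 (not isolated)
Conditions: NaBH4, THF, 0 °C; then Et3SiCl, imidazole, DMF, 0 to 23 °C; aq NaHCO3, then pH 4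
Reagents that add atoms: chlorotriethylsilane, CC[Si](Cl)(CC)CC
Why: Borohydride reduction of unsymmetrical succinic anhydrides takes place at the carbonyl next to the more substituted carbon, here C7 on quaternary C8, and silylation of the hydroxy carboxylate before acidification prevents relactonisation, so C7 is left as a protected primary alcohol and C11 as the free acid.

Step 12
Reactants: 21 C7 triethylsilyl ether C11 acid
Product: 22 C11 Se-phenyl selenoester
Conditions: N-(phenylselanyl)phthalimide, PBu3, CH2Cl2, 0 to 23 °C
Reagents that add atoms: N-(phenylselanyl)phthalimide, O=C1N([Se]c2ccccc2)C(=O)c2ccccc12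
Why: Phosphine-mediated selenoesterification converts the hindered acid under neutral conditions into the Se-phenyl selenoester, the standard precursor of an acyl radical.

Step 13
Reactants: 22 C11 Se-phenyl selenoester
Product: 26 diallyl 11-oxo-7-(triethylsilyloxy)-6,7-seco-ent-kaur-16-ene-6,19-dioate, via acyl radical 23 (not isolated), via C13 radical 24 (not isolated), via vinyl radical 25 (not isolated)
Conditions: Bu3SnH (1.3 equiv, syringe pump, 8 h), AIBN (0.2 equiv), benzene (0.003 M), 80 °C
Reagents that add atoms: none
Why: Tin radical abstraction of the phenylselanyl group gives the C11 acyl radical, which closes ring C by 6-endo-trig attack on the terminal carbon C12 of the allyl arm; the secondary C13 radical then closes ring D by 5-exo-dig attack on C16 of the propargyl arm, and the vinyl radical takes hydrogen from Bu3SnH to leave the C16=C17 methylene. The closest known reaction type is the acyl radical cascade cyclisation of selenoesters onto alkenes and alkynes under tin hydride. C13 is the only new stereocentre and is fixed by the bridge itself, because C16 can reach C13 only on the face of ring C that carries C15; C8 and C9 are already set, and C9–H is not α to a ketone until this step. The step needs 6-endo closure to prevail over 5-exo closure, decarbonylation and early reduction: acyl radicals close onto unactivated terminal alkenes largely in the 6-endo mode, quaternary C8 speeds ring closure (Thorpe–Ingold effect), a 5-exo adduct can still reach the same C13 radical by 1,2-acyl shift (Dowd–Beckwith ring expansion), and slow addition keeps the hydride concentration low. The second closure requires the conformer of the cyclohexanone radical with the propargyl arm axial, which places C10 axial as in the target, and high dilution gives it time to be populated.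

Step 14
Reactants: 26 diallyl 11-oxo-7-(triethylsilyloxy)-6,7-seco-ent-kaur-16-ene-6,19-dioate
Product: 27 diallyl 7,11-dioxo-6,7-seco-ent-kaur-16-ene-6,19-dioate
Conditions: (COCl)2, DMSO, CH2Cl2, −78 to −30 °C; Et3N, −78 to 0 °C
Reagents that add atoms: none
Why: Swern oxidation cleaves a primary triethylsilyl ether and oxidises it in the same operation, so the neopentyl C7 aldehyde forms without over-oxidation or a separate deprotection, while C8 has no hydrogen and the brief exposure to Et3N below 0 °C should not epimerise C9.

Step 15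
Reactants: 27 diallyl 7,11-dioxo-6,7-seco-ent-kaur-16-ene-6,19-dioate
Product: 28 7,11-dioxo-6,7-seco-ent-kaur-16-ene-6,19-dioic acid (CNP0408869.1)
Conditions: Pd(PPh3)4 (5 mol %), TolSO2Na, THF/MeOH, 23 °C; then aq HCl to pH 3
Reagents that add atoms: none
Why: Zerovalent palladium ionises both allyl esters (Tsuji–Trost deallylation) and the sulfinate traps the allyl groups, so the two acids are set free at room temperature under neutral conditions that spare the aldehyde, the exocyclic alkene and the C9 stereocentre.

**Compound list**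
1 | (5S)-5-{[(1S,2R,5S)-5-methyl-2-(propan-2-yl)cyclohexyl]oxy}furan-2(5H)-one, (5S)-5-(d-menthyloxy)furan-2(5H)-one | O=C1C=C[C@@H](O[C@H]2C[C@@H](C)CC[C@@H]2C(C)C)O1 | starting material
2 | nitroethane | CC[N+](=O)[O-] | starting material
3 | (4R,5S)-5-(d-menthyloxy)-4-(1-nitroethyl)dihydrofuran-2(3H)-one (4,5-trans; both epimers at the nitro carbon C10) | O=C1C[C@H](C(C)[N+](=O)[O-])[C@@H](O[C@H]2C[C@@H](C)CC[C@@H]2C(C)C)O1 | intermediate
4 | 1-chloro-3-iodopropane | ClCCCI | starting material
5 | 3-(3-chloropropyl)-5-(d-menthyloxy)-4-(1-nitroethyl)dihydrofuran-2(3H)-one (4,5-trans; C4 and C10 epimers in ent-kaurane numbering) | O=C1C(CCCCl)[C@H](C(C)[N+](=O)[O-])[C@@H](O[C@H]2C[C@@H](C)CC[C@@H]2C(C)C)O1 | intermediate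
6 | 3-(d-menthyloxy)-4-methyl-4-nitrohexahydroisobenzofuran-1(3H)-one (ring A closed; acetal C6 carries the menthyloxy group trans to the C5–C10 bond; C4 and C10 epimers) | [O-][N+](=O)C1(C)CCCC2C(=O)O[C@H](O[C@H]3C[C@@H](C)CC[C@@H]3C(C)C)[C@@H]12 | intermediate
7 | iodomethane | CI | starting material
8 | 3-(d-menthyloxy)-4,7a-dimethyl-4-nitrohexahydroisobenzofuran-1(3H)-one (cis ring fusion, C18 cis to H5; 3,3a-trans; C10 epimers) | [O-][N+](=O)C1(C)CCC[C@@]2(C)C(=O)O[C@H](O[C@H]3C[C@@H](C)CC[C@@H]3C(C)C)[C@@H]12 | intermediate
9 | 4,7a-dimethyl-4-nitrohexahydroisobenzofuran-1,3-dione (cis-fused ring A anhydride, C4 and C5 as in the target; C10 epimers) | [O-][N+](=O)C1(C)CCC[C@@]2(C)C(=O)OC(=O)[C@@H]12 | intermediate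
10 | ring A anhydride whose C10 (methyl cis to the anhydride carbons) carries C9 of a 5-(d-menthyloxy)-2-oxotetrahydrofuran-4-yl group (C9–C10 trans to the menthyloxy group) | O=C1C[C@H]([C@]2(C)CCC[C@@]3(C)C(=O)OC(=O)[C@@H]23)[C@@H](O[C@H]4C[C@@H](C)CC[C@@H]4C(C)C)O1 | intermediate
11 | prop-2-en-1-ol (allyl alcohol) | C=CCO | starting material
12 | 3-bromoprop-1-ene (allyl bromide) | C=CCBr | starting material
13 | mono-allyl ester acid from 10 (C6 allyl ester, C19 acid) | O=C1C[C@H]([C@]2(C)CCC[C@@](C)(C(=O)O)[C@H]2C(=O)OCC=C)[C@@H](O[C@H]3C[C@@H](C)CC[C@@H]3C(C)C)O1 | intermediate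
14 | diallyl 1,3-dimethyl-3-[5-(d-menthyloxy)-2-oxotetrahydrofuran-4-yl]cyclohexane-1,2-dicarboxylate (ring A as in the target; lactone 4,5-trans) | O=C1C[C@H]([C@]2(C)CCC[C@@](C)(C(=O)OCC=C)[C@H]2C(=O)OCC=C)[C@@H](O[C@H]3C[C@@H](C)CC[C@@H]3C(C)C)O1 | intermediate
15 | (3-bromoprop-1-yn-1-yl)trimethylsilane | C[Si](C)(C)C#CCBr | starting material
16 | 14 carrying a 3-(trimethylsilyl)prop-2-yn-1-yl group on C8 (C8 epimers) | O=C1C(CC#C[Si](C)(C)C)[C@H]([C@]2(C)CCC[C@@](C)(C(=O)OCC=C)[C@H]2C(=O)OCC=C)[C@@H](O[C@H]3C[C@@H](C)CC[C@@H]3C(C)C)O1 | intermediate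
17 | C8-allyl C8-[3-(trimethylsilyl)propargyl] lactone acetal (allyl trans, propargyl cis to the C9–C10 bond) | O=C1[C@](CC=C)(CC#C[Si](C)(C)C)[C@H]([C@]2(C)CCC[C@@](C)(C(=O)OCC=C)[C@H]2C(=O)OCC=C)[C@@H](O[C@H]3C[C@@H](C)CC[C@@H]3C(C)C)O1 | intermediate
18 | C8-allyl C8-propargyl lactone acetal (allyl trans, propargyl cis to the C9–C10 bond) | O=C1[C@](CC=C)(CC#C)[C@H]([C@]2(C)CCC[C@@](C)(C(=O)OCC=C)[C@H]2C(=O)OCC=C)[C@@H](O[C@H]3C[C@@H](C)CC[C@@H]3C(C)C)O1 | intermediate
19 | 2-allyl-2-propargyl-3-(ring A diallyl ester) succinic anhydride (carbonyls C7 and C11) | O=C1[C@](CC=C)(CC#C)[C@H]([C@]2(C)CCC[C@@](C)(C(=O)OCC=C)[C@H]2C(=O)OCC=C)C(=O)O1 | intermediate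
20 | sodium carboxylate (C11) with free C7 hydroxymethyl group | OC[C@](CC=C)(CC#C)[C@H]([C@]1(C)CCC[C@@](C)(C(=O)OCC=C)[C@H]1C(=O)OCC=C)C(=O)[O-].[Na+] | intermediate
21 | C11 acid with C7 as triethylsilyloxymethyl group on quaternary C8 (allyl and propargyl arms) | CC[Si](CC)(CC)OC[C@](CC=C)(CC#C)[C@H]([C@]1(C)CCC[C@@](C)(C(=O)OCC=C)[C@H]1C(=O)OCC=C)C(=O)O | intermediate
22 | Se-phenyl selenoester of 21 | CC[Si](CC)(CC)OC[C@](CC=C)(CC#C)[C@H]([C@]1(C)CCC[C@@](C)(C(=O)OCC=C)[C@H]1C(=O)OCC=C)C(=O)[Se]c1ccccc1 | intermediate
23 | C11 acyl radical | CC[Si](CC)(CC)OC[C@](CC=C)(CC#C)[C@H]([C@]1(C)CCC[C@@](C)(C(=O)OCC=C)[C@H]1C(=O)OCC=C)[C]=O | intermediate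
24 | C13 radical, ring C closed (3-oxocyclohexyl radical with axial-capable propargyl on C8) | CC[Si](CC)(CC)OC[C@@]1(CC#C)C[CH]CC(=O)[C@H]1[C@]2(C)CCC[C@@](C)(C(=O)OCC=C)[C@H]2C(=O)OCC=C | intermediate
25 | C17 vinyl radical, rings C and D closed | [CH]=C1C[C@]2(CO[Si](CC)(CC)CC)C[C@H]1CC(=O)[C@H]2[C@]1(C)CCC[C@@](C)(C(=O)OCC=C)[C@H]1C(=O)OCC=C | intermediate
26 | diallyl 11-oxo-7-(triethylsilyloxy)-6,7-seco-ent-kaur-16-ene-6,19-dioate | C=C1C[C@]2(CO[Si](CC)(CC)CC)C[C@H]1CC(=O)[C@H]2[C@]1(C)CCC[C@@](C)(C(=O)OCC=C)[C@H]1C(=O)OCC=C | intermediate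
27 | diallyl 7,11-dioxo-6,7-seco-ent-kaur-16-ene-6,19-dioate | C=C1C[C@]2(C=O)C[C@H]1CC(=O)[C@H]2[C@]1(C)CCC[C@@](C)(C(=O)OCC=C)[C@H]1C(=O)OCC=C | intermediate
28 | 7,11-dioxo-6,7-seco-ent-kaur-16-ene-6,19-dioic acid (CNP0408869.1) | C=C1C[C@]2(C=O)C[C@H]1CC(=O)[C@H]2[C@]1(C)CCC[C@@](C)(C(=O)O)[C@H]1C(=O)O | target

Total step count: 15. Longest linear sequence: 15 steps (from 1; all other components are commercial reagents).

**Steps most likely to fail**

Step 13 (cascade). The acyl radical may close in the 5-exo mode and the resulting primary radical may be caught by the alkyne, the acyl radical may lose CO, or the C13 radical may be reduced before the conformer needed for the second closure is reached. The fallback sets out from acid 21 and returns at 26; both ring closures are then exo and ring D forms first. Acid 21 would be converted into N-methoxy-N-methylamide F1 (MeNHOMe·HCl, EDC, DMAP) and reduced to aldehyde F2 (i-Bu2AlH, −78 °C). Bu3SnH/AIBN would add a stannyl radical to the alkyne terminus, the vinyl radical would close ring D by 5-exo-trig attack on C13, and the primary C12 radical would close ring C by 6-exo attack on the aldehyde carbon. This would give stannyl alcohol F3 (only the C13 epimer with C12 syn to C9 can close ring C). Protodestannylation (CF3CO2H, CH2Cl2, 0 °C) to alcohol F4 and Dess–Martin oxidation would give 26.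

Step 9 (quaternisation of C8). The tertiary enolate next to the tert-alkyl-substituted C9 may be alkylated too slowly, on oxygen, or be quenched by proton transfer. The fallback sets out from 16 and returns at 17, replacing the enolate SN2 step by a radical allylation. The enolate of 16 would be selenenylated (LiN(iPr)2; PhSeCl) to selenide F5. The C8 radical generated from it (Bu3SnCH2CH=CH2, AIBN, benzene, 80 °C; Keck allylation) would take up the allyl group anti to the C9 substituent to give 17, which buffered fluoride would convert into 18.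

Step 11 (differentiation of C7 and C11). Hydride may attack C11 instead of C7, or the hydroxy acid may lactonise before it is silylated. The fallback sets out from anhydride 19 and returns at 27. Anhydride 19 would be opened with PhSeH/pyridine at the less hindered carbonyl C11 to selenoester acid F6, and the C7 acid would be converted into S-ethyl thioester F7 (EtSH, EDC, DMAP). The radical cascade of step 13 run on F7 would give bicyclic thioester F8. Fukuyama reduction (Et3SiH, 5% Pd/CaCO3 poisoned with Pb(OAc)2, acetone, 23 °C) would give aldehyde 27.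

**Further compounds**
F1 | step 13 | N-methoxy-N-methylamide of acid 21 (C11) | CC[Si](CC)(CC)OC[C@](CC=C)(CC#C)[C@H]([C@]1(C)CCC[C@@](C)(C(=O)OCC=C)[C@H]1C(=O)OCC=C)C(=O)N(C)OC
F2 | step 13 | C11 aldehyde corresponding to 21 | CC[Si](CC)(CC)OC[C@](CC=C)(CC#C)[C@H]([C@]1(C)CCC[C@@](C)(C(=O)OCC=C)[C@H]1C(=O)OCC=C)C=O
F3 | step 13 | diallyl 11-hydroxy-17-(tributylstannyl)-7-(triethylsilyloxy)-6,7-seco-ent-kaur-16-ene-6,19-dioate (C11 epimers) | CCCC[Sn](CCCC)(CCCC)C=C1C[C@]2(CO[Si](CC)(CC)CC)C[C@H]1CC(O)[C@H]2[C@]1(C)CCC[C@@](C)(C(=O)OCC=C)[C@H]1C(=O)OCC=C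
F4 | step 13 | diallyl 11-hydroxy-7-(triethylsilyloxy)-6,7-seco-ent-kaur-16-ene-6,19-dioate (C11 epimers) | C=C1C[C@]2(CO[Si](CC)(CC)CC)C[C@H]1CC(O)[C@H]2[C@]1(C)CCC[C@@](C)(C(=O)OCC=C)[C@H]1C(=O)OCC=C
F5 | step 9 | C8-(phenylselanyl) derivative of 16 (C8 epimers) | O=C1C(CC#C[Si](C)(C)C)([Se]c2ccccc2)[C@H]([C@]2(C)CCC[C@@](C)(C(=O)OCC=C)[C@H]2C(=O)OCC=C)[C@@H](O[C@H]3C[C@@H](C)CC[C@@H]3C(C)C)O1
F6 | step 11 | C11 Se-phenyl selenoester C7 carboxylic acid from 19 | OC(=O)[C@](CC=C)(CC#C)[C@H]([C@]1(C)CCC[C@@](C)(C(=O)OCC=C)[C@H]1C(=O)OCC=C)C(=O)[Se]c1ccccc1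
F7 | step 11 | C11 Se-phenyl selenoester C7 S-ethyl thioester | CCSC(=O)[C@](CC=C)(CC#C)[C@H]([C@]1(C)CCC[C@@](C)(C(=O)OCC=C)[C@H]1C(=O)OCC=C)C(=O)[Se]c1ccccc1
F8 | step 11 | diallyl 11-oxo-6,7-seco-ent-kaur-16-ene-6,19-dioate 7-(S-ethyl thioate) | C=C1C[C@]2(C(=O)SCC)C[C@H]1CC(=O)[C@H]2[C@]1(C)CCC[C@@](C)(C(=O)OCC=C)[C@H]1C(=O)OCC=C
A1 | direct plan | [(1S)-1-(2-bromoprop-2-en-1-yl)-5-methoxy-2-(trimethylsilyl)cyclohexa-2,5-dien-1-yl]methyl 6-chloro-2,6-dimethyl-7-oxocyclohept-1-ene-1-carboxylate (C4 epimers) | C=C(Br)C[C@]1(COC(=O)C2=C(C)CCCC(C)(Cl)C2=O)C([Si](C)(C)C)=CCC(OC)=C1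
A2 | direct plan | 16-bromo-11-oxo-6,7:13,16-diseco-ent-kaura-12,16-dien-6,7-olid-19-oic acid | C=C(Br)C[C@]2(CO3)CC=CC(=O)[C@H]2[C@]1(C)CCC[C@@](C)(C(=O)O)[C@H]1C3=O
A3 | direct plan | 7-hydroxy-11-oxo-6,7-seco-ent-kaur-16-ene-6,19-dioic acid | C=C1C[C@]2(CO)C[C@H]1CC(=O)[C@H]2[C@]1(C)CCC[C@@](C)(C(=O)O)[C@H]1C(=O)O
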